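**Retrosynthetic overview**

1. Target 35 is (3S,5R,3'S,6E,6'E)-4',5'-didehydro-5,6-dihydro-4,5'-retro-β,β-carotene-3,5,3'-triol (carotenoid locants; ring A = C1–C6 with the 3,5-diol, ring B = C1'–C6' cyclohexadiene). The last disconnection is C11–C12, into C15 dienyne diol 21 (ring A) and C25 octaenyl iodide 33 (ring B).
2. Enabling feature: in the retro-polyene, C11–C12 (like its mirror C11'–C12') is a single bond between two sp2 CH carbons. C11 ends the unsubstituted C10=C11 unit and C12 is the CH end of the trisubstituted C12=C13(CH3) alkene. C11 can therefore enter as a terminal alkyne carbon (syn hydrostannation sets 10E), and C12/C12' as the two ends of one C2-symmetric C10 tetraene diiodide 32 (two-fold methylalumination of a dienediyne).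
3. Ring B is ring A minus water, so both C15 enynes come from one enone 19 (C5 ketone): CH3 addition gives the C5 carbinol of ring A; enol triflation and methylation give C4'=C5' of ring B.
4. Only one carbocycle is formed (C5–C6 bond, step 10, shared by rings A and B). Nickel-catalysed reductive cyclisation of acyclic ynal 16 adds C5 and H syn across C6≡C7 and so fixes the exocyclic 6E/6'E alkene (chain cis to C1). C3 comes from epoxide 7, C1 from isobutyronitrile, the 8E enyne from iodide 5.
5. Order: ring closure (step 10), divergence to 21 and 25, first Stille coupling at C11'–C12' (step 22), then tandem hydrostannation/Stille coupling at C11–C12 (step 23), which gives unprotected 35.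

Key step: step 23

Assumption: epoxide 7 is bought as the (R)-enantiomer (catalogue compound; it is also the product of hydrolytic kinetic resolution of the racemate).
Remark: from 14 on, all operations are run under argon in dim light.

**Route**

Step 1
Reactants: 1 1,4-bis(trimethylsilyl)buta-1,3-diyne
Product: 3 buta-1,3-diyn-1-yl(trimethyl)silane, via lithium silylbutadiynide 2 (not isolated)
Conditions: MeLi·LiBr (1.0 equiv), Et2O, rt; then H2O, 0 °C; used as a dried solution
Reagents that add atoms: none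
Why: Nucleophilic cleavage of one C–Si bond by MeLi·LiBr stops at the mono-acetylide, and protonation gives the terminal diyne needed for carbometalation.

Step 2
Reactants: 3 buta-1,3-diyn-1-yl(trimethyl)silane
Product: 5 [(3E)-4-iodo-3-methylbut-3-en-1-yn-1-yl]trimethylsilane, via alkenylalane 4 (not isolated)
Conditions: Me3Al (2 equiv), Cp2ZrCl2 (0.25 equiv), ClCH2CH2Cl, rt; then I2, THF, −30 °C
Reagents that add atoms: trimethylaluminium C[Al](C)C; iodine II
Why: Zirconium-catalysed methylalumination (Negishi carboalumination) adds CH3 and aluminium syn across the terminal alkyne only, and iodinolysis with retention gives the E-iodide that later becomes the 8E and 8'E alkenes.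

Step 3
Reactants: 6 2-methylpropanenitrile; 7 (2R)-2-{2-[(4-methoxybenzyl)oxy]ethyl}oxirane
Product: 9 (4S)-4-hydroxy-6-[(4-methoxybenzyl)oxy]-2,2-dimethylhexanenitrile, via lithiated isobutyronitrile 8 (not isolated)
Conditions: LiN(iPr)2, THF, −78 °C; then 7, −78 °C to rt; H2O
Reagents that add atoms: none
Why: SN2 opening of the terminal epoxide at its CH2 carbon by the nitrile-stabilised carbanion builds the quaternary carbon C1 and leaves the carbinol stereocentre (future C3 and C3') untouched.

Step 4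
Reactants: 9 (4S)-4-hydroxy-6-[(4-methoxybenzyl)oxy]-2,2-dimethylhexanenitrile
Product: 10 (4S)-4-[(tert-butyldimethylsilyl)oxy]-6-[(4-methoxybenzyl)oxy]-2,2-dimethylhexanenitrile
Conditions: tert-butyldimethylsilyl chloride, imidazole, DMF, rt
Reagents that add atoms: tert-butyldimethylsilyl chloride CC(C)(C)[Si](C)(C)Cl
Why: Standard silyl protection of the secondary alcohol, which also prevents its cyclisation onto the nitrile.

Step 5
Reactants: 10 (4S)-4-[(tert-butyldimethylsilyl)oxy]-6-[(4-methoxybenzyl)oxy]-2,2-dimethylhexanenitrile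
Product: 12 (4S)-4-[(tert-butyldimethylsilyl)oxy]-6-[(4-methoxybenzyl)oxy]-2,2-dimethylhexanal, via aluminio imine 11 (not isolated)
Conditions: iBu2AlH (1.3 equiv), CH2Cl2, −78 °C; then aqueous KNaC4H4O6 (potassium sodium tartrate), rt
Reagents that add atoms: water O
Why: Partial reduction of the nitrile stops at the N-aluminio imine, which is hydrolysed on work-up to the non-enolisable α-quaternary aldehyde.

Step 6
Reactants: 12 (4S)-4-[(tert-butyldimethylsilyl)oxy]-6-[(4-methoxybenzyl)oxy]-2,2-dimethylhexanal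
Product: 13 tert-butyl({(3S)-1-[(4-methoxybenzyl)oxy]-5,5-dimethylhept-6-yn-3-yl}oxy)dimethylsilane
Conditions: dimethyl (1-diazo-2-oxopropyl)phosphonate, K2CO3, MeOH, 0 °C to rt
Reagents that add atoms: dimethyl (1-diazo-2-oxopropyl)phosphonate COP(=O)(OC)C(=[N+]=[N-])C(C)=O
Why: Seyferth–Gilbert homologation with the Ohira–Bestmann reagent converts the aldehyde into the terminal alkyne whose carbons become C6 and C7.

Step 7
Reactants: 13 tert-butyl({(3S)-1-[(4-methoxybenzyl)oxy]-5,5-dimethylhept-6-yn-3-yl}oxy)dimethylsilane; 5 [(3E)-4-iodo-3-methylbut-3-en-1-yn-1-yl]trimethylsilane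
Product: 14 tert-butyl({(3S,8E)-1-[(4-methoxybenzyl)oxy]-5,5,9-trimethyl-11-(trimethylsilyl)undec-8-ene-6,10-diyn-3-yl}oxy)dimethylsilane
Conditions: Pd(PPh3)4 (5 mol%), CuI (10 mol%), iPr2NH, THF, rt
Reagents that add atoms: none
Why: Sonogashira coupling joins the alkyne to alkenyl iodide 5 with retention of the E geometry and completes the C1–C11 carbon chain.

Step 8
Reactants: 14 tert-butyl({(3S,8E)-1-[(4-methoxybenzyl)oxy]-5,5,9-trimethyl-11-(trimethylsilyl)undec-8-ene-6,10-diyn-3-yl}oxy)dimethylsilane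
Product: 15 (3S,8E)-3-[(tert-butyldimethylsilyl)oxy]-5,5,9-trimethyl-11-(trimethylsilyl)undec-8-ene-6,10-diyn-1-ol
Conditions: DDQ (1.2 equiv), CH2Cl2/pH 7 buffer, 0 °C
Reagents that add atoms: none
Why: Oxidative removal of the p-methoxybenzyl ether with DDQ leaves both silyl groups and the electron-poor enediyne untouched.

Step 9
Reactants: 15 (3S,8E)-3-[(tert-butyldimethylsilyl)oxy]-5,5,9-trimethyl-11-(trimethylsilyl)undec-8-ene-6,10-diyn-1-ol
Product: 16 (3S,8E)-3-[(tert-butyldimethylsilyl)oxy]-5,5,9-trimethyl-11-(trimethylsilyl)undec-8-ene-6,10-diynal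
Conditions: Dess–Martin periodinane, NaHCO3, CH2Cl2, 0 °C to rt
Reagents that add atoms: none
Why: Dess–Martin oxidation under buffered conditions gives the β-silyloxy aldehyde without β-elimination.

Step 10
Reactants: 16 (3S,8E)-3-[(tert-butyldimethylsilyl)oxy]-5,5,9-trimethyl-11-(trimethylsilyl)undec-8-ene-6,10-diynal
Product: 18 (2E,5S)-5-[(tert-butyldimethylsilyl)oxy]-3,3-dimethyl-2-[(2E)-3-methyl-5-(trimethylsilyl)pent-2-en-4-yn-1-ylidene]cyclohexan-1-ol (both C1 epimers), via triethylsilyl ether 17 (not isolated)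
Conditions: Ni(cod)2 (15 mol%), PBu3 (30 mol%), Et3SiH (5 equiv), THF, 0 °C to rt, slow addition of 16; then HF·pyridine, pyridine, THF, 0 °C
Reagents that add atoms: none
Why: Nickel-catalysed reductive ynal cyclisation, in which oxidative cyclisation of the aldehyde and the tethered alkyne on zerovalent nickel gives an oxanickelacyclopentene with C5 and nickel cis on the new C6=C7 bond and Si–H cleavage replaces nickel by hydrogen with retention, so the 6-exo ring closure (C5–C6 bond) should give only the 6E exocyclic alkene with the chain cis to C1, the carbinol configuration at C5 being irrelevant.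

Step 11
Reactants: 18 (2E,5S)-5-[(tert-butyldimethylsilyl)oxy]-3,3-dimethyl-2-[(2E)-3-methyl-5-(trimethylsilyl)pent-2-en-4-yn-1-ylidene]cyclohexan-1-ol
Product: 19 (2E,5S)-5-[(tert-butyldimethylsilyl)oxy]-3,3-dimethyl-2-[(2E)-3-methyl-5-(trimethylsilyl)pent-2-en-4-yn-1-ylidene]cyclohexan-1-one
Conditions: Dess–Martin periodinane, NaHCO3, CH2Cl2, 0 °C, dark
Reagents that add atoms: none
Why: Dess–Martin oxidation of the allylic alcohol gives the cross-conjugated enone without acid, base or nucleophile that could isomerise the kinetically set exocyclic alkene.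

Step 12
Reactants: 19 (2E,5S)-5-[(tert-butyldimethylsilyl)oxy]-3,3-dimethyl-2-[(2E)-3-methyl-5-(trimethylsilyl)pent-2-en-4-yn-1-ylidene]cyclohexan-1-one
Product: 20 (1R,2E,5S)-5-[(tert-butyldimethylsilyl)oxy]-1,3,3-trimethyl-2-[(2E)-3-methyl-5-(trimethylsilyl)pent-2-en-4-yn-1-ylidene]cyclohexan-1-ol
Conditions: CeCl3 (3 equiv), MeLi (3 equiv), THF, −78 °C; H2O
Reagents that add atoms: methyllithium [Li]C
Why: 1,2-Addition of the organocerium reagent (no enolisation or conjugate addition) should occur by equatorial attack because the axial trajectory is blocked by the axial C1 methyl group, which places the new C5 hydroxyl axial and trans to the equatorial C3 silyloxy group (5R).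

Step 13
Reactants: 20 (1R,2E,5S)-5-[(tert-butyldimethylsilyl)oxy]-1,3,3-trimethyl-2-[(2E)-3-methyl-5-(trimethylsilyl)pent-2-en-4-yn-1-ylidene]cyclohexan-1-ol
Product: 21 (1S,3R,4E)-3,5,5-trimethyl-4-[(2E)-3-methylpent-2-en-4-yn-1-ylidene]cyclohexane-1,3-diol
Conditions: Bu4NF (3 equiv), THF, 0 °C to rt
Reagents that add atoms: none
Why: Fluoride removes the silyl ether and the alkynylsilane in one operation under basic conditions that the tertiary allylic alcohol tolerates.

Step 14
Reactants: 19 (2E,5S)-5-[(tert-butyldimethylsilyl)oxy]-3,3-dimethyl-2-[(2E)-3-methyl-5-(trimethylsilyl)pent-2-en-4-yn-1-ylidene]cyclohexan-1-one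
Product: 23 (3S,6E)-3-[(tert-butyldimethylsilyl)oxy]-5,5-dimethyl-6-[(2E)-3-methyl-5-(trimethylsilyl)pent-2-en-4-yn-1-ylidene]cyclohex-1-en-1-yl trifluoromethanesulfonate, via potassium dienolate 22 (not isolated)
Conditions: KN(SiMe3)2 (1.1 equiv), THF, −78 °C; then N-phenylbis(trifluoromethanesulfonimide), −78 to 0 °C
Reagents that add atoms: N-phenylbis(trifluoromethanesulfonimide) FC(F)(F)S(=O)(=O)N(c1ccccc1)S(=O)(=O)C(F)(F)F
Why: Kinetic enolisation can occur only towards C4 because C6 carries no hydrogen, and O-triflation of the cross-conjugated dienolate leaves the C6=C7 geometry untouched.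

Step 15
Reactants: 23 (3S,6E)-3-[(tert-butyldimethylsilyl)oxy]-5,5-dimethyl-6-[(2E)-3-methyl-5-(trimethylsilyl)pent-2-en-4-yn-1-ylidene]cyclohex-1-en-1-yl trifluoromethanesulfonate
Product: 24 tert-butyl({(1S,4E)-3,5,5-trimethyl-4-[(2E)-3-methyl-5-(trimethylsilyl)pent-2-en-4-yn-1-ylidene]cyclohex-2-en-1-yl}oxy)dimethylsilane
Conditions: MeZnCl (2 equiv), Pd(PPh3)4 (5 mol%), THF, rt
Reagents that add atoms: methylzinc chloride C[Zn]Cl
Why: Negishi coupling of the dienyl triflate installs the C5' methyl group and thereby the C4'=C5' bond of ring B regiospecifically, with no carbocation that could scramble the 6'E alkene.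

Step 16
Reactants: 24 tert-butyl({(1S,4E)-3,5,5-trimethyl-4-[(2E)-3-methyl-5-(trimethylsilyl)pent-2-en-4-yn-1-ylidene]cyclohex-2-en-1-yl}oxy)dimethylsilane
Product: 25 (1S,4E)-3,5,5-trimethyl-4-[(2E)-3-methylpent-2-en-4-yn-1-ylidene]cyclohex-2-en-1-ol
Conditions: Bu4NF (3 equiv), THF, 0 °C to rt
Reagents that add atoms: none
Why: Fluoride cleaves the silyl ether and the alkynylsilane together and leaves the allylic alcohol and the 6'E dienyne untouched.

Step 17
Reactants: 25 (1S,4E)-3,5,5-trimethyl-4-[(2E)-3-methylpent-2-en-4-yn-1-ylidene]cyclohex-2-en-1-ol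
Product: 26 (1S,4E)-3,5,5-trimethyl-4-[(2E,4E)-3-methyl-5-(tributylstannyl)penta-2,4-dien-1-ylidene]cyclohex-2-en-1-ol
Conditions: PdCl2(PPh3)2 (2 mol%), Bu3SnH (1.2 equiv), THF, 0 °C, dark; filtration through Et3N-deactivated silica
Reagents that add atoms: tributyltin hydride CCCC[SnH](CCCC)CCCC
Why: Palladium-catalysed hydrostannation adds Sn–H syn to the terminal alkyne with tin on the unhindered terminal carbon, which gives the E-alkenylstannane (10'E).

Step 18
Reactants: 27 dimethyl (2E,4E)-hexa-2,4-dienedioate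
Product: 28 (2E,4E)-hexa-2,4-diene-1,6-diol
Conditions: iBu2AlH (4.5 equiv), CH2Cl2, −78 to 0 °C; aqueous KNaC4H4O6
Reagents that add atoms: none
Why: 1,2-Reduction of both ester groups by the aluminium hydride preserves the E,E-diene.

Step 19
Reactants: 28 (2E,4E)-hexa-2,4-diene-1,6-diol
Product: 29 (2E,4E)-hexa-2,4-dienedial
Conditions: MnO2 (excess), CH2Cl2, rt
Reagents that add atoms: none
Why: MnO2 oxidises the bis-allylic diol selectively to the dialdehyde without touching the diene geometry.

Step 20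
Reactants: 29 (2E,4E)-hexa-2,4-dienedial
Product: 30 (3E,5E)-octa-3,5-diene-1,7-diyne
Conditions: Me3SiCHN2 (2.5 equiv), LiN(iPr)2 (2.5 equiv), THF, −78 °C to rt; kept as a solution
Reagents that add atoms: (trimethylsilyl)diazomethane C[Si](C)(C)C=[N+]=[N-]
Why: Colvin rearrangement, in which addition of lithiated (trimethylsilyl)diazomethane, Peterson-type elimination and 1,2-hydrogen shift of the alkylidene carbene convert each enal group into a terminal alkyne under non-nucleophilic conditions that avoid conjugate addition.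

Step 21
Reactants: 30 (3E,5E)-octa-3,5-diene-1,7-diyne
Product: 32 (1E,3E,5E,7E)-1,8-diiodo-2,7-dimethylocta-1,3,5,7-tetraene, via bis-alkenylalane 31 (not isolated)
Conditions: Me3Al (5 equiv), Cp2ZrCl2 (1 equiv), ClCH2CH2Cl, rt, dark; then I2 (2.5 equiv), THF, −30 °C
Reagents that add atoms: trimethylaluminium C[Al](C)C; iodine II
Why: Two-fold zirconium-catalysed methylalumination adds CH3 and aluminium syn to each terminal alkyne and iodinolysis with retention gives the all-E diiodide, which sets 12E and 12'E and installs both C13 methyl groups.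

Step 22
Reactants: 26 (1S,4E)-3,5,5-trimethyl-4-[(2E,4E)-3-methyl-5-(tributylstannyl)penta-2,4-dien-1-ylidene]cyclohex-2-en-1-ol; 32 (1E,3E,5E,7E)-1,8-diiodo-2,7-dimethylocta-1,3,5,7-tetraene
Product: 33 (1S,4E)-4-[(2E,4E,6E,8E,10E,12E)-13-iodo-3,7,12-trimethyltrideca-2,4,6,8,10,12-hexaen-1-ylidene]-3,5,5-trimethylcyclohex-2-en-1-ol
Conditions: 32 (3 equiv), Pd2(dba)3 (2.5 mol%), AsPh3 (20 mol%), NMP, rt, dark
Reagents that add atoms: none
Why: Stille–Migita coupling with an excess of the C2-symmetric diiodide should give mainly the mono-coupled C25 iodide with retention at both alkenes (C11'–C12' bond), the unreacted diiodide being recovered.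

Step 23
Reactants: 21 (1S,3R,4E)-3,5,5-trimethyl-4-[(2E)-3-methylpent-2-en-4-yn-1-ylidene]cyclohexane-1,3-diol; 33 (1S,4E)-4-[(2E,4E,6E,8E,10E,12E)-13-iodo-3,7,12-trimethyltrideca-2,4,6,8,10,12-hexaen-1-ylidene]-3,5,5-trimethylcyclohex-2-en-1-ol
Product: 35 (3S,5R,3'S,6E,6'E)-4',5'-didehydro-5,6-dihydro-4,5'-retro-β,β-carotene-3,5,3'-triol, via trienylstannane 34 (not isolated)
Conditions: 21 (1.3 equiv), Pd2(dba)3 (2.5 mol%), P(2-furyl)3 (10 mol%), Bu3SnH (1.25 equiv, slow addition), THF, 0 °C, dark; then 33 (1.0 equiv) in NMP, rt, dark, argon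
Reagents that add atoms: none
Why: Tandem palladium-catalysed hydrostannation/Stille–Migita coupling: Sn–H adds syn to the terminal alkyne of 21 with tin on C11 to give E-trienylstannane 34, and once the tin hydride is consumed zerovalent palladium inserts into the C12–I bond of 33, the trienyl group passes from tin to divalent palladium and reductive elimination forms the C11–C12 bond, all with retention. The closest known reaction types are the one-pot hydrostannation/Stille sequence and the alkenyl–alkenyl Stille coupling used to assemble carotenoid polyenes. No ring is closed and no stereocentre is created; the step creates the C10=C11 alkene (E by syn addition) and keeps the 12E geometry set by carboalumination. The selectivity needed is stannylation at C11 and coupling in the presence of three free hydroxyl groups, one of them tertiary and allylic: the methyl-branched C9 shields C10, any internal (C10) stannane is too hindered to transmetalate at a useful rate, and the neutral, base-free conditions at room temperature in the dark should leave the C5 carbinol and the polyene untouched. The operation turns a C15 dienyne and the C25 iodide directly into the unprotected undecaene, so no step follows it.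

**Compound list**

1 | 1,4-bis(trimethylsilyl)buta-1,3-diyne | C[Si](C)(C)C#CC#C[Si](C)(C)C | starting material
2 | lithium 4-(trimethylsilyl)buta-1,3-diyn-1-ide | [Li]C#CC#C[Si](C)(C)C | intermediate
3 | buta-1,3-diyn-1-yl(trimethyl)silane | C#CC#C[Si](C)(C)C | intermediate
4 | dimethyl[(1E)-2-methyl-4-(trimethylsilyl)but-1-en-3-yn-1-yl]alumane | C[Al](C)/C=C(C)/C#C[Si](C)(C)C | intermediate
5 | [(3E)-4-iodo-3-methylbut-3-en-1-yn-1-yl]trimethylsilane | I/C=C(C)/C#C[Si](C)(C)C | intermediate
6 | 2-methylpropanenitrile | CC(C)C#N | starting material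
7 | (2R)-2-{2-[(4-methoxybenzyl)oxy]ethyl}oxirane | C1[C@H](O1)CCOCc2ccc(OC)cc2 | starting material
8 | 2-lithio-2-methylpropanenitrile | [Li]C(C)(C)C#N | intermediate
9 | (4S)-4-hydroxy-6-[(4-methoxybenzyl)oxy]-2,2-dimethylhexanenitrile | N#CC(C)(C)C[C@H](O)CCOCc1ccc(OC)cc1 | intermediate
10 | (4S)-4-[(tert-butyldimethylsilyl)oxy]-6-[(4-methoxybenzyl)oxy]-2,2-dimethylhexanenitrile | N#CC(C)(C)C[C@H](O[Si](C)(C)C(C)(C)C)CCOCc1ccc(OC)cc1 | intermediate
11 | N-(diisobutylalumanyl) aldimine of 12 | CC(C)C[Al](CC(C)C)N=CC(C)(C)C[C@H](O[Si](C)(C)C(C)(C)C)CCOCc1ccc(OC)cc1 | intermediate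
12 | (4S)-4-[(tert-butyldimethylsilyl)oxy]-6-[(4-methoxybenzyl)oxy]-2,2-dimethylhexanal | O=CC(C)(C)C[C@H](O[Si](C)(C)C(C)(C)C)CCOCc1ccc(OC)cc1 | intermediate
13 | tert-butyl({(3S)-1-[(4-methoxybenzyl)oxy]-5,5-dimethylhept-6-yn-3-yl}oxy)dimethylsilane | C#CC(C)(C)C[C@H](O[Si](C)(C)C(C)(C)C)CCOCc1ccc(OC)cc1 | intermediate
14 | tert-butyl({(3S,8E)-1-[(4-methoxybenzyl)oxy]-5,5,9-trimethyl-11-(trimethylsilyl)undec-8-ene-6,10-diyn-3-yl}oxy)dimethylsilane | C[Si](C)(C)C#C/C(C)=C/C#CC(C)(C)C[C@H](O[Si](C)(C)C(C)(C)C)CCOCc1ccc(OC)cc1 | intermediate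
15 | (3S,8E)-3-[(tert-butyldimethylsilyl)oxy]-5,5,9-trimethyl-11-(trimethylsilyl)undec-8-ene-6,10-diyn-1-ol | C[Si](C)(C)C#C/C(C)=C/C#CC(C)(C)C[C@H](O[Si](C)(C)C(C)(C)C)CCO | intermediate
16 | (3S,8E)-3-[(tert-butyldimethylsilyl)oxy]-5,5,9-trimethyl-11-(trimethylsilyl)undec-8-ene-6,10-diynal | C[Si](C)(C)C#C/C(C)=C/C#CC(C)(C)C[C@H](O[Si](C)(C)C(C)(C)C)CC=O | intermediate
17 | triethylsilyl ether of 18 | C[Si](C)(C)C#C/C(C)=C/C=C1\C(C)(C)C[C@H](O[Si](C)(C)C(C)(C)C)CC1O[Si](CC)(CC)CC | intermediate
18 | (2E,5S)-5-[(tert-butyldimethylsilyl)oxy]-3,3-dimethyl-2-[(2E)-3-methyl-5-(trimethylsilyl)pent-2-en-4-yn-1-ylidene]cyclohexan-1-ol (both C1 epimers) | C[Si](C)(C)C#C/C(C)=C/C=C1\C(C)(C)C[C@H](O[Si](C)(C)C(C)(C)C)CC1O | intermediate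
19 | (2E,5S)-5-[(tert-butyldimethylsilyl)oxy]-3,3-dimethyl-2-[(2E)-3-methyl-5-(trimethylsilyl)pent-2-en-4-yn-1-ylidene]cyclohexan-1-one | C[Si](C)(C)C#C/C(C)=C/C=C1\C(C)(C)C[C@H](O[Si](C)(C)C(C)(C)C)CC1=O | intermediate
20 | (1R,2E,5S)-5-[(tert-butyldimethylsilyl)oxy]-1,3,3-trimethyl-2-[(2E)-3-methyl-5-(trimethylsilyl)pent-2-en-4-yn-1-ylidene]cyclohexan-1-ol | C[Si](C)(C)C#C/C(C)=C/C=C1\C(C)(C)C[C@H](O[Si](C)(C)C(C)(C)C)C[C@@]1(C)O | intermediate
21 | (1S,3R,4E)-3,5,5-trimethyl-4-[(2E)-3-methylpent-2-en-4-yn-1-ylidene]cyclohexane-1,3-diol | C#C/C(C)=C/C=C1\C(C)(C)C[C@H](O)C[C@@]1(C)O | intermediate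
22 | potassium dienolate of 19 | [K]OC1=C[C@@H](O[Si](C)(C)C(C)(C)C)CC(C)(C)\C1=C/C=C(C)/C#C[Si](C)(C)C | intermediate
23 | (3S,6E)-3-[(tert-butyldimethylsilyl)oxy]-5,5-dimethyl-6-[(2E)-3-methyl-5-(trimethylsilyl)pent-2-en-4-yn-1-ylidene]cyclohex-1-en-1-yl trifluoromethanesulfonate | FC(F)(F)S(=O)(=O)OC1=C[C@@H](O[Si](C)(C)C(C)(C)C)CC(C)(C)\C1=C/C=C(C)/C#C[Si](C)(C)C | intermediate
24 | tert-butyl({(1S,4E)-3,5,5-trimethyl-4-[(2E)-3-methyl-5-(trimethylsilyl)pent-2-en-4-yn-1-ylidene]cyclohex-2-en-1-yl}oxy)dimethylsilane | CC1=C[C@@H](O[Si](C)(C)C(C)(C)C)CC(C)(C)\C1=C/C=C(C)/C#C[Si](C)(C)C | intermediate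
25 | (1S,4E)-3,5,5-trimethyl-4-[(2E)-3-methylpent-2-en-4-yn-1-ylidene]cyclohex-2-en-1-ol | CC1=C[C@@H](O)CC(C)(C)\C1=C/C=C(C)/C#C | intermediate
26 | (1S,4E)-3,5,5-trimethyl-4-[(2E,4E)-3-methyl-5-(tributylstannyl)penta-2,4-dien-1-ylidene]cyclohex-2-en-1-ol | CC1=C[C@@H](O)CC(C)(C)\C1=C/C=C(C)/C=C/[Sn](CCCC)(CCCC)CCCC | intermediate
27 | dimethyl (2E,4E)-hexa-2,4-dienedioate | COC(=O)/C=C/C=C/C(=O)OC | starting material
28 | (2E,4E)-hexa-2,4-diene-1,6-diol | OC/C=C/C=C/CO | intermediate
29 | (2E,4E)-hexa-2,4-dienedial | O=C/C=C/C=C/C=O | intermediate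
30 | (3E,5E)-octa-3,5-diene-1,7-diyne | C#C/C=C/C=C/C#C | intermediate
31 | [(1E,3E,5E,7E)-2,7-dimethylocta-1,3,5,7-tetraene-1,8-diyl]bis(dimethylalumane) | C[Al](C)/C=C(C)/C=C/C=C/C(C)=C/[Al](C)C | intermediate
32 | (1E,3E,5E,7E)-1,8-diiodo-2,7-dimethylocta-1,3,5,7-tetraene | I/C=C(C)/C=C/C=C/C(C)=C/I | intermediate
33 | (1S,4E)-4-[(2E,4E,6E,8E,10E,12E)-13-iodo-3,7,12-trimethyltrideca-2,4,6,8,10,12-hexaen-1-ylidene]-3,5,5-trimethylcyclohex-2-en-1-ol | CC1=C[C@@H](O)CC(C)(C)\C1=C/C=C(C)/C=C/C=C(C)/C=C/C=C/C(C)=C/I | intermediate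
34 | (1S,3R,4E)-3,5,5-trimethyl-4-[(2E,4E)-3-methyl-5-(tributylstannyl)penta-2,4-dien-1-ylidene]cyclohexane-1,3-diol | CCCC[Sn](CCCC)(CCCC)/C=C/C(C)=C/C=C1\C(C)(C)C[C@H](O)C[C@@]1(C)O | intermediate
35 | (3S,5R,3'S,6E,6'E)-4',5'-didehydro-5,6-dihydro-4,5'-retro-β,β-carotene-3,5,3'-triol | CC1=C[C@@H](O)CC(C)(C)\C1=C/C=C(C)/C=C/C=C(C)/C=C/C=C/C(C)=C/C=C/C(C)=C/C=C1\C(C)(C)C[C@H](O)C[C@@]1(C)O | target

**Step count and risks**

Total step count: 23. Longest linear sequence: 15 steps (steps 3–11, 14–17, 22, 23).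

Steps most likely to fail:

Step 10. The oxidative cyclisation may be slow at the neopentylic alkyne carbon C6, and nickel may be diverted into oligomerisation through the silyl alkyne or the enyne. The fallback sets out from 16 and uses a cationic rhodium–bisphosphine catalyst ([Rh(dppe)]BF4, CH2Cl2, rt) for intramolecular alkyne hydroacylation. Insertion into the aldehyde C–H bond and cis-addition of acyl and hydride across C6≡C7 should give the same 6E geometry and lead directly to enone 19, where the route is rejoined; steps 10 and 11 become one step and no new compound is made (F0).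

Step 12. The methyl addition may show poor facial selectivity at C5. The fallback makes the C5 carbinol from the ring-B alkene instead of the ketone. It sets out from 24, which is epoxidised at C4=C5 (mCPBA, NaHCO3, CH2Cl2, −20 °C). Attack should occur anti to the bulky allylic silyloxy group, on the terminal and most electron-rich double bond of the conjugated system, to give the anti-4,5-epoxide of 24 F1. Bu4NF removes both silyl groups to give the epoxy alcohol F2. NaAlH2(OCH2CH2OCH3)2 (THF, 0 °C) should then deliver hydride from the C3 alkoxide to C4, on the face opposite to the epoxide oxygen, so that the oxygen stays on C5 trans to the C3 hydroxyl. The product is diol 21, where the route is rejoined before step 23.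

Step 23. Hydrostannation may be regio-impure, the stannane may protodestannylate, or the polyene may undergo E/Z isomerisation and homocoupling during a slow transmetalation. The fallback is a Suzuki–Miyaura coupling and sets out from 21. Copper-catalysed formal hydroboration (bis(pinacolato)diboron, CuCl, Xantphos, NaOtBu, MeOH, THF, rt) should give the E-trienyl pinacol boronate F3 by syn borylcupration with boron on C11. F3 is coupled with iodide 33 (Pd(OAc)2, SPhos, K3PO4, THF/H2O, rt, dark) and gives target 35 directly.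

**Further compounds**

F0 | step 10 | none | none
F1 | step 12 | tert-butyl-dimethylsilyl ether of the anti-4,5-epoxide of 24 (epoxide oxygen trans to the C3 silyloxy group, alkynylsilane retained) | C[Si](C)(C)C#C/C(C)=C/C=C1\C(C)(C)C[C@H](O[Si](C)(C)C(C)(C)C)[C@H]2O[C@@]12C
F2 | step 12 | desilylated anti-4,5-epoxy-3-ol with terminal alkyne | C#C/C(C)=C/C=C1\C(C)(C)C[C@H](O)[C@H]2O[C@@]12C
F3 | step 23 | (1S,3R,4E)-3,5,5-trimethyl-4-[(2E,4E)-3-methyl-5-(4,4,5,5-tetramethyl-1,3,2-dioxaborolan-2-yl)penta-2,4-dien-1-ylidene]cyclohexane-1,3-diol | CC1(C)OB(/C=C/C(C)=C/C=C2\C(C)(C)C[C@H](O)C[C@@]2(C)O)OC1(C)C
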